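The plan rests on cutting the C5–C10 and C8–C9 bonds of the decalin. One thermal intramolecular Diels–Alder reaction of an open-chain triene makes both bonds, closes ring B as the cycloadduct and ring A through the C1–C4 tether, and sets C5, C9 and the quaternary C10 together. It exploits the trans-fused rings A and B in which the C9 substituent and the C20 methyl on C10 lie on one face opposite H5: this maps onto an (E)-enoate C9=C10 adding endo to a diene C5=C6–C7=C8. The precursor 13 is an (E,E,Z)-triene with a β-methyl enoate, a C3 dioxolane, a quaternary C4 stereocentre (methyl, ethyl ester) and a C7 silyloxy diene.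

Key step: step 11

Remark 1: labdane numbering is used throughout (C17 on C8, C18 equatorial and C19 axial on C4, C20 on C10); bicyclic C15 intermediates are named as 12,13,14,15,16-pentanorlabdanes, ring stereocentres not restated in a name are as in 14, and the SMILES in the list fix every configuration.
Remark 2: enolates, ylides and other salts made in situ by deprotonation are treated as activated forms of their parent compounds and carry no number of their own.
Remark 3: the (R)-monomethyl ester of 3-methylglutaric acid (17) is taken as the commercial enantiopure half-ester.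

Step 1
Reactants: 1 ethyl (3S)-3-hydroxybutanoate
Product: 2 ethyl (2S,3S)-3-hydroxy-2-methylbutanoate
Conditions: LiN(iPr)2 (2.2 equiv), THF, −78 → −20 °C; MeI, DMPU, −78 → 0 °C; aq. NH4Cl
Reagents that add atoms: iodomethane, CI
Why: Fráter–Seebach alkylation, in which the chelated lithium alkoxide–enolate dianion should be methylated on the face anti to the C3 methyl group to give the anti (2S,3S) ester, and only the C3 centre has to be secure because C2 is enolised again in step 2.

Step 2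
Reactants: 2 ethyl (2S,3S)-3-hydroxy-2-methylbutanoate
Product: 3 ethyl (2S,3S)-3-hydroxy-2-(hydroxymethyl)-2-methylbutanoate
Conditions: LiN(iPr)2 (2.2 equiv), THF, −78 → −15 °C; CH2O (gas, from cracked paraformaldehyde), −78 → −40 °C; aq. NH4Cl
Reagents that add atoms: formaldehyde, C=O
Why: Second Fráter–Seebach reaction (aldol-type hydroxymethylation) in which the tetrasubstituted dianion should again be attacked anti to the C3 methyl group of the chelate, so that the quaternary centre (future C4) is set as 2S and any minor diastereomer can be removed at this diol stage.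

Step 3
Reactants: 3 ethyl (2S,3S)-3-hydroxy-2-(hydroxymethyl)-2-methylbutanoate
Product: 4 ethyl (2S,3S)-2-{[(tert-butyldimethylsilyl)oxy]methyl}-3-hydroxy-2-methylbutanoate
Conditions: TBSCl (1.05 equiv), imidazole, CH2Cl2, 0 °C
Reagents that add atoms: tert-butyldimethylsilyl chloride, CC(C)(C)[Si](C)(C)Cl
Why: Selective silyl ether formation at the primary hydroxyl, the secondary one next to the quaternary carbon being much slower.

Step 4
Reactants: 4 ethyl (2S,3S)-2-{[(tert-butyldimethylsilyl)oxy]methyl}-3-hydroxy-2-methylbutanoate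
Product: 5 ethyl (2S)-2-{[(tert-butyldimethylsilyl)oxy]methyl}-2-methyl-3-oxobutanoate
Conditions: Dess–Martin periodinane, NaHCO3, CH2Cl2, 0 → 23 °C
Reagents that add atoms: none
Why: Dess–Martin oxidation of the secondary alcohol gives a β-keto ester whose quaternary α-carbon bears no hydrogen and therefore cannot racemise.

Step 5
Reactants: 5 ethyl (2S)-2-{[(tert-butyldimethylsilyl)oxy]methyl}-2-methyl-3-oxobutanoate; 6 methyl (2E)-4-bromo-3-methylbut-2-enoate
Product: 7 1-ethyl 8-methyl (2S,6E)-2-{[(tert-butyldimethylsilyl)oxy]methyl}-2,6-dimethyl-3-oxooct-6-enedioate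
Conditions: LiN(iPr)2 (1.05 equiv), THF, −78 °C; then 6, DMPU, −78 → −30 °C
Reagents that add atoms: none
Why: Kinetic enolate alkylation, in which only the ketone methyl group (C2) can be deprotonated and SN2 displacement of the allylic bromide should keep the (E)-enoate geometry, the β-methyl group disfavouring conjugate addition.

Step 6
Reactants: 7 1-ethyl 8-methyl (2S,6E)-2-{[(tert-butyldimethylsilyl)oxy]methyl}-2,6-dimethyl-3-oxooct-6-enedioate
Product: 8 methyl (2E)-5-{2-[(2S)-3-{[tert-butyl(dimethyl)silyl]oxy}-1-ethoxy-2-methyl-1-oxopropan-2-yl]-1,3-dioxolan-2-yl}-3-methylpent-2-enoate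
Conditions: (TMSOCH2)2 (3 equiv), TMSOTf (0.1 equiv), CH2Cl2, −78 → 0 °C; pyridine quench
Reagents that add atoms: 1,2-bis(trimethylsilyloxy)ethane, C[Si](C)(C)OCCO[Si](C)(C)C
Why: Silyl-triflate-catalysed ketalisation with the bis-silyl glycol ether, an aprotic method suited to hindered ketones, masks C3 before the neighbouring carbon is raised to the aldehyde.

Step 7
Reactants: 8 methyl (2E)-5-{2-[(2S)-3-{[tert-butyl(dimethyl)silyl]oxy}-1-ethoxy-2-methyl-1-oxopropan-2-yl]-1,3-dioxolan-2-yl}-3-methylpent-2-enoate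
Product: 9 methyl (2E)-5-{2-[(2S)-1-ethoxy-3-hydroxy-2-methyl-1-oxopropan-2-yl]-1,3-dioxolan-2-yl}-3-methylpent-2-enoate
Conditions: Bu4NF, AcOH, THF, 0 → 23 °C
Reagents that add atoms: none
Why: Fluoride-mediated silyl ether cleavage, buffered with acetic acid so that the β-hydroxy ester does not undergo retro-aldol cleavage.

Step 8
Reactants: 9 methyl (2E)-5-{2-[(2S)-1-ethoxy-3-hydroxy-2-methyl-1-oxopropan-2-yl]-1,3-dioxolan-2-yl}-3-methylpent-2-enoate
Product: 10 methyl (2E)-5-{2-[(2S)-1-ethoxy-2-methyl-1,3-dioxopropan-2-yl]-1,3-dioxolan-2-yl}-3-methylpent-2-enoate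
Conditions: Dess–Martin periodinane, NaHCO3, CH2Cl2, 0 → 23 °C
Reagents that add atoms: none
Why: Dess–Martin oxidation to the C5 aldehyde, which has no α-hydrogen and is stable once C3 is a ketal.

Step 9
Reactants: 10 methyl (2E)-5-{2-[(2S)-1-ethoxy-2-methyl-1,3-dioxopropan-2-yl]-1,3-dioxolan-2-yl}-3-methylpent-2-enoate; 11 diethyl (2-oxobutyl)phosphonate
Product: 12 ethyl (2S,3E)-2-{2-[(3E)-5-methoxy-3-methyl-5-oxopent-3-en-1-yl]-1,3-dioxolan-2-yl}-2-methyl-5-oxohept-3-enoate
Conditions: 11, NaH, THF, 0 °C; then 10, 0 → 40 °C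
Reagents that add atoms: none
Why: Horner–Wadsworth–Emmons olefination with the preformed β-ketophosphonate anion should give the (E)-enone, and the absence of hydroxide or alkoxide protects the α-formyl ester from deformylation.

Step 10
Reactants: 12 ethyl (2S,3E)-2-{2-[(3E)-5-methoxy-3-methyl-5-oxopent-3-en-1-yl]-1,3-dioxolan-2-yl}-2-methyl-5-oxohept-3-enoate
Product: 13 ethyl (2S,3E,5Z)-5-[(tert-butyldimethylsilyl)oxy]-2-{2-[(3E)-5-methoxy-3-methyl-5-oxopent-3-en-1-yl]-1,3-dioxolan-2-yl}-2-methylhepta-3,5-dienoate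
Conditions: TBSOTf, Et3N, CH2Cl2, −78 → 0 °C
Reagents that add atoms: tert-butyldimethylsilyl trifluoromethanesulfonate, CC(C)(C)[Si](C)(C)OS(=O)(=O)C(F)(F)F
Why: Soft enolisation and silylation of the ethyl ketone (silyl enol ether formation) should give the (Z)-enol ether, which places the C17 methyl outside the s-cis diene, while the esters are not enolised under these conditions.

Step 11
Reactants: 13 ethyl (2S,3E,5Z)-5-[(tert-butyldimethylsilyl)oxy]-2-{2-[(3E)-5-methoxy-3-methyl-5-oxopent-3-en-1-yl]-1,3-dioxolan-2-yl}-2-methylhepta-3,5-dienoate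
Product: 14 19-ethyl 11-methyl (4S,5S,8S,9R,10R)-7-[(tert-butyldimethylsilyl)oxy]-3,3-(ethylenedioxy)-12,13,14,15,16-pentanorlabd-6-ene-11,19-dioate
Conditions: PhMe (0.01 M), BHT (0.1 equiv), Et3N (0.1 equiv), sealed tube, 180 °C
Reagents that add atoms: none
Why: Concerted but asynchronous thermal [4+2] cycloaddition between the silyloxy diene C5=C6–C7=C8 and the enoate C9=C10 forms C5–C10 and C8–C9, the closest known reaction type being the thermal type 1 intramolecular Diels–Alder reaction of 1,7,9-decatrienoates that carry a 2-silyloxy diene. Ring B closes as the six-membered cycloadduct ring and ring A closes in the fused mode, the four-atom tether C1–C4 linking the diene terminus C5 to the dienophile carbon C10 in a chair-like loop. Suprafacial addition transfers the (E)-enoate geometry to C9/C10 (C11 cis to C20) and the (Z)-enol ether geometry to C8 (C17 cis to C11, erased in step 19), and the ester-endo, tether-anti arrangement sets the trans C5/C10 ring fusion. The absolute configuration comes from the existing C4 stereocentre, which in the chair-like tether puts the flat ester axial, syn to the developing C20 methyl, and the C18 methyl equatorial, so that one diene face is used. The step needs endo (trans-fusing) and diene-facial selectivity: the first rests on the (E)-enoate with its carbonyl under the diene and on the chair-like tether, the second on the smaller steric demand of an ester than of a methyl group in the axial site, which is a modest bias, so the minor trans-fused diastereomer and any cis-fused adducts are expected to need chromatographic removal. The geminal substitution at C4 and the C3 dioxolane favour the coiled conformer and should let the β,β-disubstituted enoate react below the temperature at which the silyl enol ether is lost.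

Step 12
Reactants: 14 19-ethyl 11-methyl (4S,5S,8S,9R,10R)-7-[(tert-butyldimethylsilyl)oxy]-3,3-(ethylenedioxy)-12,13,14,15,16-pentanorlabd-6-ene-11,19-dioate
Product: 15 ethyl 7-[(tert-butyldimethylsilyl)oxy]-3,3-(ethylenedioxy)-11-hydroxy-12,13,14,15,16-pentanorlabd-6-en-19-oate
Conditions: iBu2AlH (2.2 equiv), CH2Cl2, −78 → −40 °C; Rochelle salt
Reagents that add atoms: none
Why: Ester reduction with diisobutylaluminium hydride, in which the secondary C11 methyl ester should react well before the axial C19 ethyl ester on the quaternary C4 next to the dioxolane, the silyl enol ether being inert.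

Step 13
Reactants: 15 ethyl 7-[(tert-butyldimethylsilyl)oxy]-3,3-(ethylenedioxy)-11-hydroxy-12,13,14,15,16-pentanorlabd-6-en-19-oate
Product: 16 ethyl 7-[(tert-butyldimethylsilyl)oxy]-3,3-(ethylenedioxy)-11-oxo-12,13,14,15,16-pentanorlabd-6-en-19-oate
Conditions: Pr4N[RuO4] (5 mol %), NMO, 4 Å MS, CH2Cl2, 23 °C
Reagents that add atoms: none
Why: Ley–Griffith oxidation under neutral conditions is tolerated by the silyl enol ether, and the aldehyde is the equatorial, thermodynamically preferred C9 epimer.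

Step 14
Reactants: 17 (3R)-5-methoxy-3-methyl-5-oxopentanoic acid
Product: 18 methyl (3S)-4-iodo-3-methylbutanoate
Conditions: PhI(OAc)2, I2, hν (tungsten lamp), cyclohexane, 80 °C
Reagents that add atoms: iodine, II
Why: Radical iododecarboxylation (Hunsdiecker-type reaction) of the free acid generates the primary radical next to, not at, the stereocentre, which is therefore untouched.

Step 15
Reactants: 18 methyl (3S)-4-iodo-3-methylbutanoate
Product: 19 [(2S)-4-methoxy-2-methyl-4-oxobutyl]triphenylphosphonium iodide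
Conditions: PPh3, MeCN, 82 °C
Reagents that add atoms: triphenylphosphine, c1ccc(cc1)P(c1ccccc1)c1ccccc1
Why: SN2 quaternisation of triphenylphosphine by the primary iodide (phosphonium salt formation).

Step 16
Reactants: 16 ethyl 7-[(tert-butyldimethylsilyl)oxy]-3,3-(ethylenedioxy)-11-oxo-12,13,14,15,16-pentanorlabd-6-en-19-oate; 19 [(2S)-4-methoxy-2-methyl-4-oxobutyl]triphenylphosphonium iodide
Product: 20 19-ethyl 15-methyl (11Z,13S)-7-[(tert-butyldimethylsilyl)oxy]-3,3-(ethylenedioxy)labda-6,11-diene-15,19-dioate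
Conditions: 19, KN(SiMe3)2, THF, −78 → 0 °C; then 16, −78 → 23 °C
Reagents that add atoms: none
Why: Wittig olefination with a non-stabilised ylide is expected to give mainly the (Z)-alkene, whose geometry is irrelevant because the bond is hydrogenated in step 18, while the silyl enol ether keeps C7 out of reach of the ylide.

Step 17
Reactants: 20 19-ethyl 15-methyl (11Z,13S)-7-[(tert-butyldimethylsilyl)oxy]-3,3-(ethylenedioxy)labda-6,11-diene-15,19-dioate
Product: 21 19-ethyl 15-methyl (11Z,13S)-3,3-(ethylenedioxy)-7-oxolabd-11-ene-15,19-dioate (8-methyl equatorial)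
Conditions: Bu4NF, THF, 0 °C; then DBU (0.2 equiv), 23 °C; aq. NH4Cl
Reagents that add atoms: none
Why: Fluoride cleavage of the silyl enol ether gives the C7 ketone, and base-mediated epimerisation at C8 should move the methyl group from the axial position syn to C20 to the equatorial one.

Step 18
Reactants: 21 19-ethyl 15-methyl (11Z,13S)-3,3-(ethylenedioxy)-7-oxolabd-11-ene-15,19-dioate (8-methyl equatorial)
Product: 22 19-ethyl 15-methyl (13R)-3,3-(ethylenedioxy)-7-oxolabdane-15,19-dioate (8-methyl equatorial)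
Conditions: H2 (1 atm), Pt/C, EtOAc, 23 °C
Reagents that add atoms: none
Why: Heterogeneous catalytic hydrogenation of the disubstituted alkene, with platinum chosen over palladium to avoid double-bond migration toward the allylic C13 stereocentre, leaves the ketone and esters untouched.

Step 19
Reactants: 22 19-ethyl 15-methyl (13R)-3,3-(ethylenedioxy)-7-oxolabdane-15,19-dioate (8-methyl equatorial)
Product: 23 19-ethyl 15-methyl (13R)-3,3-(ethylenedioxy)-7-[(trifluoromethylsulfonyl)oxy]labd-7-ene-15,19-dioate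
Conditions: iPr2NMgBr (from iPr2NH and EtMgBr), Et2O, 0 → 23 °C; then PhNTf2, DMPU, 0 → 23 °C
Reagents that add atoms: N-phenylbis(trifluoromethanesulfonimide), O=S(=O)(N(c1ccccc1)S(=O)(=O)C(F)(F)F)C(F)(F)F
Why: Thermodynamic enolisation with the magnesium amide followed by enolate O-triflation should favour the tetrasubstituted C7=C8 enolate, which also points away from the ring fusion, and C8 becomes trigonal so that its configuration is erased.

Step 20
Reactants: 23 19-ethyl 15-methyl (13R)-3,3-(ethylenedioxy)-7-[(trifluoromethylsulfonyl)oxy]labd-7-ene-15,19-dioate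
Product: 24 19-ethyl 15-methyl (13R)-3-oxo-7-[(trifluoromethylsulfonyl)oxy]labd-7-ene-15,19-dioate
Conditions: TsOH·H2O, acetone/H2O (10:1), 50 °C
Reagents that add atoms: water, O
Why: Acid-catalysed ketal hydrolysis frees the C3 ketone while the vinyl triflate and both esters are stable to aqueous acid and no acid-sensitive alkene is present yet.

Step 21
Reactants: 24 19-ethyl 15-methyl (13R)-3-oxo-7-[(trifluoromethylsulfonyl)oxy]labd-7-ene-15,19-dioate
Product: 27 19-ethyl 15-methyl (13R)-2-hydroxy-3-oxo-7-[(trifluoromethylsulfonyl)oxy]labd-7-ene-15,19-dioate (2-OH equatorial), via trimethylsilyl enol ether 25 (not isolated), via 2-trimethylsilyloxy 3-ketone 26 (not isolated)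
Conditions: TMSOTf, Et3N, CH2Cl2, 0 °C, cold NaHCO3 wash; crude in CH2Cl2, mCPBA, NaHCO3, −20 → 0 °C; then 1 M HCl, THF, 23 °C
Reagents that add atoms: 3-chloroperbenzoic acid, OOC(=O)c1cccc(Cl)c1
Why: Rubottom oxidation, in which enolisation is only possible toward C2 because C4 is quaternary and the peracid should attack the enol ether face opposite the axial C19 ester and C20 methyl, placing the new C2 oxygen equatorial and cis to H5, the electron-poor vinyl triflate being inert.

Step 22
Reactants: 27 19-ethyl 15-methyl (13R)-2-hydroxy-3-oxo-7-[(trifluoromethylsulfonyl)oxy]labd-7-ene-15,19-dioate (2-OH equatorial)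
Product: 28 19-ethyl 15-methyl (13R)-2,3-dihydroxy-7-[(trifluoromethylsulfonyl)oxy]labd-7-ene-15,19-dioate (2-OH equatorial; 3-OH axial)
Conditions: LiBH(s-Bu)3 (L-Selectride, 3 equiv), THF, −78 °C; aq. NH4Cl
Reagents that add atoms: none
Why: Ketone reduction with a bulky trialkylborohydride should deliver hydride along the equatorial direction, away from the 1,3-diaxial hydrogens on C1 and C5, and so give the axial C3 alcohol cis to the C2 hydroxyl.

Step 23
Reactants: 28 19-ethyl 15-methyl (13R)-2,3-dihydroxy-7-[(trifluoromethylsulfonyl)oxy]labd-7-ene-15,19-dioate (2-OH equatorial; 3-OH axial)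
Product: 29 19-ethyl 15-methyl (13R)-2,3-(isopropylidenedioxy)-7-[(trifluoromethylsulfonyl)oxy]labd-7-ene-15,19-dioate
Conditions: Me2C(OMe)2, PPTS, CH2Cl2, 23 °C
Reagents that add atoms: 2,2-dimethoxypropane, COC(C)(C)OC
Why: Acetonide formation (acid-catalysed transketalisation) on the cis-diol protects both hydroxyls so that only the C19 hydroxyl can be acetylated later.

Step 24
Reactants: 29 19-ethyl 15-methyl (13R)-2,3-(isopropylidenedioxy)-7-[(trifluoromethylsulfonyl)oxy]labd-7-ene-15,19-dioate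
Product: 30 19-ethyl 15-methyl (13R)-2,3-(isopropylidenedioxy)labd-7-ene-15,19-dioate
Conditions: Pd(OAc)2 (5 mol %), PPh3 (10 mol %), Bu3N, HCO2H, DMF, 60 °C
Reagents that add atoms: none
Why: Palladium-catalysed formate reduction of the vinyl triflate (oxidative addition to zerovalent palladium, formate decarboxylation, reductive elimination) replaces the triflate by hydrogen and leaves the double bond at C7=C8.

Step 25
Reactants: 30 19-ethyl 15-methyl (13R)-2,3-(isopropylidenedioxy)labd-7-ene-15,19-dioate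
Product: 31 (13R)-19-ethoxy-2,3-(isopropylidenedioxy)-19-oxolabd-7-en-15-oic acid
Conditions: LiOH, THF/MeOH/H2O, 23 °C; then 1 M HCl to pH 4, 0 °C
Reagents that add atoms: lithium hydroxide, [Li+].[OH-]
Why: Saponification should cleave only the unhindered C15 methyl ester, the axial C19 ethyl ester on the quaternary carbon being inert at this temperature.

Step 26
Reactants: 31 (13R)-19-ethoxy-2,3-(isopropylidenedioxy)-19-oxolabd-7-en-15-oic acid
Product: 32 (13R)-19-hydroxy-2,3-(isopropylidenedioxy)labd-7-en-15-oic acid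
Conditions: LiEt3BH (6 equiv), THF, 0 → 40 °C; then 1 M HCl to pH 4, 0 °C
Reagents that add atoms: none
Why: Ester reduction with lithium triethylborohydride, which first turns the acid into its lithium carboxylate and does not reduce it further, while the hindered C19 ester is reduced to the primary alcohol.

Step 27
Reactants: 32 (13R)-19-hydroxy-2,3-(isopropylidenedioxy)labd-7-en-15-oic acid
Product: 34 (13R)-19-acetoxy-2,3-(isopropylidenedioxy)labd-7-en-15-oic acid, via mixed acetic anhydride 33 (not isolated)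
Conditions: Ac2O, pyridine, DMAP (cat.), CH2Cl2, 23 °C; then H2O, THF, NaHCO3, 23 °C; acidify to pH 4
Reagents that add atoms: acetic anhydride, CC(=O)OC(C)=O
Why: DMAP-catalysed acetylation of the only free hydroxyl, the mixed anhydride formed at the carboxyl group being hydrolysed back to the acid in the aqueous bicarbonate stage.

Step 28
Reactants: 34 (13R)-19-acetoxy-2,3-(isopropylidenedioxy)labd-7-en-15-oic acid
Product: 35 (2S,3R,4R,5S,9R,10S,13R)-19-acetoxy-2,3-dihydroxylabd-7-en-15-oic acid (CNP0164890.1)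
Conditions: AcOH/H2O (4:1), 45 °C
Reagents that add atoms: none
Why: Mild aqueous-acid hydrolysis of the acetonide (acetal cleavage), under which the primary acetate and the trisubstituted alkene should survive.

Compound list
1 | ethyl (3S)-3-hydroxybutanoate | CCOC(=O)C[C@H](C)O | starting material
2 | ethyl (2S,3S)-3-hydroxy-2-methylbutanoate | CCOC(=O)[C@@H](C)[C@H](C)O | intermediate
3 | ethyl (2S,3S)-3-hydroxy-2-(hydroxymethyl)-2-methylbutanoate | CCOC(=O)[C@@](C)(CO)[C@H](C)O | intermediate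
4 | ethyl (2S,3S)-2-{[(tert-butyldimethylsilyl)oxy]methyl}-3-hydroxy-2-methylbutanoate | CCOC(=O)[C@@](C)(CO[Si](C)(C)C(C)(C)C)[C@H](C)O | intermediate
5 | ethyl (2S)-2-{[(tert-butyldimethylsilyl)oxy]methyl}-2-methyl-3-oxobutanoate | CCOC(=O)[C@@](C)(CO[Si](C)(C)C(C)(C)C)C(C)=O | intermediate
6 | methyl (2E)-4-bromo-3-methylbut-2-enoate | COC(=O)/C=C(\C)CBr | starting material
7 | 1-ethyl 8-methyl (2S,6E)-2-{[(tert-butyldimethylsilyl)oxy]methyl}-2,6-dimethyl-3-oxooct-6-enedioate | COC(=O)/C=C(\C)CCC(=O)[C@@](C)(C(=O)OCC)CO[Si](C)(C)C(C)(C)C | intermediate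
8 | methyl (2E)-5-{2-[(2S)-3-{[tert-butyl(dimethyl)silyl]oxy}-1-ethoxy-2-methyl-1-oxopropan-2-yl]-1,3-dioxolan-2-yl}-3-methylpent-2-enoate | COC(=O)/C=C(\C)CCC1(OCCO1)[C@@](C)(C(=O)OCC)CO[Si](C)(C)C(C)(C)C | intermediate
9 | methyl (2E)-5-{2-[(2S)-1-ethoxy-3-hydroxy-2-methyl-1-oxopropan-2-yl]-1,3-dioxolan-2-yl}-3-methylpent-2-enoate | COC(=O)/C=C(\C)CCC1(OCCO1)[C@@](C)(C(=O)OCC)CO | intermediate
10 | methyl (2E)-5-{2-[(2S)-1-ethoxy-2-methyl-1,3-dioxopropan-2-yl]-1,3-dioxolan-2-yl}-3-methylpent-2-enoate | COC(=O)/C=C(\C)CCC1(OCCO1)[C@@](C)(C(=O)OCC)C=O | intermediate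
11 | diethyl (2-oxobutyl)phosphonate | CCC(=O)CP(=O)(OCC)OCC | starting material
12 | ethyl (2S,3E)-2-{2-[(3E)-5-methoxy-3-methyl-5-oxopent-3-en-1-yl]-1,3-dioxolan-2-yl}-2-methyl-5-oxohept-3-enoate | COC(=O)/C=C(\C)CCC1(OCCO1)[C@@](C)(C(=O)OCC)/C=C/C(=O)CC | intermediate
13 | ethyl (2S,3E,5Z)-5-[(tert-butyldimethylsilyl)oxy]-2-{2-[(3E)-5-methoxy-3-methyl-5-oxopent-3-en-1-yl]-1,3-dioxolan-2-yl}-2-methylhepta-3,5-dienoate (key-step precursor) | COC(=O)/C=C(\C)CCC1(OCCO1)[C@@](C)(C(=O)OCC)/C=C/C(O[Si](C)(C)C(C)(C)C)=C/C | intermediate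
14 | 19-ethyl 11-methyl (4S,5S,8S,9R,10R)-7-[(tert-butyldimethylsilyl)oxy]-3,3-(ethylenedioxy)-12,13,14,15,16-pentanorlabd-6-ene-11,19-dioate (key-step product; trans-fused, C19 ester axial and cis to C20, C11 ester cis to C20, 8-methyl cis to C11) | CCOC(=O)[C@@]1(C)[C@H]2C=C(O[Si](C)(C)C(C)(C)C)[C@@H](C)[C@@H](C(=O)OC)[C@]2(C)CCC13OCCO3 | intermediate
15 | ethyl 7-[(tert-butyldimethylsilyl)oxy]-3,3-(ethylenedioxy)-11-hydroxy-12,13,14,15,16-pentanorlabd-6-en-19-oate | CCOC(=O)[C@@]1(C)[C@H]2C=C(O[Si](C)(C)C(C)(C)C)[C@@H](C)[C@@H](CO)[C@]2(C)CCC13OCCO3 | intermediate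
16 | ethyl 7-[(tert-butyldimethylsilyl)oxy]-3,3-(ethylenedioxy)-11-oxo-12,13,14,15,16-pentanorlabd-6-en-19-oate | CCOC(=O)[C@@]1(C)[C@H]2C=C(O[Si](C)(C)C(C)(C)C)[C@@H](C)[C@@H](C=O)[C@]2(C)CCC13OCCO3 | intermediate
17 | (3R)-5-methoxy-3-methyl-5-oxopentanoic acid | COC(=O)C[C@H](C)CC(=O)O | starting material
18 | methyl (3S)-4-iodo-3-methylbutanoate | COC(=O)C[C@H](C)CI | intermediate
19 | [(2S)-4-methoxy-2-methyl-4-oxobutyl]triphenylphosphonium iodide | COC(=O)C[C@H](C)C[P+](c1ccccc1)(c1ccccc1)c1ccccc1.[I-] | intermediate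
20 | 19-ethyl 15-methyl (11Z,13S)-7-[(tert-butyldimethylsilyl)oxy]-3,3-(ethylenedioxy)labda-6,11-diene-15,19-dioate | CCOC(=O)[C@@]1(C)[C@H]2C=C(O[Si](C)(C)C(C)(C)C)[C@@H](C)[C@@H](/C=C\[C@@H](C)CC(=O)OC)[C@]2(C)CCC13OCCO3 | intermediate
21 | 19-ethyl 15-methyl (11Z,13S)-3,3-(ethylenedioxy)-7-oxolabd-11-ene-15,19-dioate (8-methyl equatorial) | CCOC(=O)[C@@]1(C)[C@H]2CC(=O)[C@H](C)[C@@H](/C=C\[C@@H](C)CC(=O)OC)[C@]2(C)CCC13OCCO3 | intermediate
22 | 19-ethyl 15-methyl (13R)-3,3-(ethylenedioxy)-7-oxolabdane-15,19-dioate (8-methyl equatorial) | CCOC(=O)[C@@]1(C)[C@H]2CC(=O)[C@H](C)[C@@H](CC[C@@H](C)CC(=O)OC)[C@]2(C)CCC13OCCO3 | intermediate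
23 | 19-ethyl 15-methyl (13R)-3,3-(ethylenedioxy)-7-[(trifluoromethylsulfonyl)oxy]labd-7-ene-15,19-dioate | CCOC(=O)[C@@]1(C)[C@H]2CC(OS(=O)(=O)C(F)(F)F)=C(C)[C@@H](CC[C@@H](C)CC(=O)OC)[C@]2(C)CCC13OCCO3 | intermediate
24 | 19-ethyl 15-methyl (13R)-3-oxo-7-[(trifluoromethylsulfonyl)oxy]labd-7-ene-15,19-dioate | CCOC(=O)[C@@]1(C)[C@H]2CC(OS(=O)(=O)C(F)(F)F)=C(C)[C@@H](CC[C@@H](C)CC(=O)OC)[C@]2(C)CCC1=O | intermediate
25 | 19-ethyl 15-methyl (13R)-7-[(trifluoromethylsulfonyl)oxy]-3-(trimethylsilyloxy)labda-2,7-diene-15,19-dioate | CCOC(=O)[C@@]1(C)[C@H]2CC(OS(=O)(=O)C(F)(F)F)=C(C)[C@@H](CC[C@@H](C)CC(=O)OC)[C@]2(C)CC=C1O[Si](C)(C)C | intermediate (not isolated)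
26 | 19-ethyl 15-methyl (13R)-3-oxo-7-[(trifluoromethylsulfonyl)oxy]-2-(trimethylsilyloxy)labd-7-ene-15,19-dioate (2-O equatorial) | CCOC(=O)[C@@]1(C)[C@H]2CC(OS(=O)(=O)C(F)(F)F)=C(C)[C@@H](CC[C@@H](C)CC(=O)OC)[C@]2(C)C[C@H](O[Si](C)(C)C)C1=O | intermediate (not isolated)
27 | 19-ethyl 15-methyl (13R)-2-hydroxy-3-oxo-7-[(trifluoromethylsulfonyl)oxy]labd-7-ene-15,19-dioate (2-OH equatorial, cis to H5) | CCOC(=O)[C@@]1(C)[C@H]2CC(OS(=O)(=O)C(F)(F)F)=C(C)[C@@H](CC[C@@H](C)CC(=O)OC)[C@]2(C)C[C@H](O)C1=O | intermediate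
28 | 19-ethyl 15-methyl (13R)-2,3-dihydroxy-7-[(trifluoromethylsulfonyl)oxy]labd-7-ene-15,19-dioate (2-OH equatorial, 3-OH axial, both cis to H5) | CCOC(=O)[C@@]1(C)[C@H]2CC(OS(=O)(=O)C(F)(F)F)=C(C)[C@@H](CC[C@@H](C)CC(=O)OC)[C@]2(C)C[C@H](O)[C@@H]1O | intermediate
29 | 19-ethyl 15-methyl (13R)-2,3-(isopropylidenedioxy)-7-[(trifluoromethylsulfonyl)oxy]labd-7-ene-15,19-dioate | CCOC(=O)[C@@]1(C)[C@H]2CC(OS(=O)(=O)C(F)(F)F)=C(C)[C@@H](CC[C@@H](C)CC(=O)OC)[C@]2(C)C[C@@H]3OC(C)(C)O[C@H]13 | intermediate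
30 | 19-ethyl 15-methyl (13R)-2,3-(isopropylidenedioxy)labd-7-ene-15,19-dioate | CCOC(=O)[C@@]1(C)[C@H]2CC=C(C)[C@@H](CC[C@@H](C)CC(=O)OC)[C@]2(C)C[C@@H]3OC(C)(C)O[C@H]13 | intermediate
31 | (13R)-19-ethoxy-2,3-(isopropylidenedioxy)-19-oxolabd-7-en-15-oic acid | CCOC(=O)[C@@]1(C)[C@H]2CC=C(C)[C@@H](CC[C@@H](C)CC(=O)O)[C@]2(C)C[C@@H]3OC(C)(C)O[C@H]13 | intermediate
32 | (13R)-19-hydroxy-2,3-(isopropylidenedioxy)labd-7-en-15-oic acid | OC[C@@]1(C)[C@H]2CC=C(C)[C@@H](CC[C@@H](C)CC(=O)O)[C@]2(C)C[C@@H]3OC(C)(C)O[C@H]13 | intermediate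
33 | acetic (13R)-19-acetoxy-2,3-(isopropylidenedioxy)labd-7-en-15-oic anhydride | CC(=O)OC[C@@]1(C)[C@H]2CC=C(C)[C@@H](CC[C@@H](C)CC(=O)OC(C)=O)[C@]2(C)C[C@@H]3OC(C)(C)O[C@H]13 | intermediate (not isolated)
34 | (13R)-19-acetoxy-2,3-(isopropylidenedioxy)labd-7-en-15-oic acid | CC(=O)OC[C@@]1(C)[C@H]2CC=C(C)[C@@H](CC[C@@H](C)CC(=O)O)[C@]2(C)C[C@@H]3OC(C)(C)O[C@H]13 | intermediate
35 | (2S,3R,4R,5S,9R,10S,13R)-19-acetoxy-2,3-dihydroxylabd-7-en-15-oic acid (CNP0164890.1) | CC(=O)OC[C@@]1(C)[C@H]2CC=C(C)[C@@H](CC[C@@H](C)CC(=O)O)[C@]2(C)C[C@H](O)[C@@H]1O | target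

Total step count: 28. Longest linear sequence: 26 steps (steps 1–13, then 16–28); the side-chain fragment 19 takes 2 steps (14 and 15).

Steps most likely to fail

Step 11 (key step). The β,β-disubstituted enoate may cyclise so slowly that loss of the silyl enol ether or oligomerisation competes, and the endo and diene-facial selectivities may be low. The fallback keeps the same two bonds but changes the dienophile activation. From 13, iBu2AlH at −78 °C should reduce only the conjugated methyl ester to give the allylic alcohol, ethyl (2S,3E,5Z)-5-[(tert-butyldimethylsilyl)oxy]-2-{2-[(3E)-5-hydroxy-3-methylpent-3-en-1-yl]-1,3-dioxolan-2-yl}-2-methylhepta-3,5-dienoate F1. MnO2 then oxidises it to the (E)-enal, ethyl (2S,3E,5Z)-5-[(tert-butyldimethylsilyl)oxy]-2-methyl-2-{2-[(3E)-3-methyl-5-oxopent-3-en-1-yl]-1,3-dioxolan-2-yl}hepta-3,5-dienoate F2. This more electrophilic dienophile should undergo the same cycloaddition at about 110–130 °C in toluene. Its adduct is aldehyde 16, so the route is rejoined at 16 and steps 12 and 13 fall away.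

Step 19. Enolisation may go toward C6 instead of C8 or fail to equilibrate, and the magnesium enolate may attack the side-chain ester. The fallback makes the alkene by alcohol elimination instead of enolate trapping. From 22, LiBH(s-Bu)3 should reduce the C7 ketone from the equatorial side to the axial alcohol, 19-ethyl 15-methyl (13R)-3,3-(ethylenedioxy)-7-hydroxylabdane-15,19-dioate F3. POCl3 in pyridine then eliminates it in an anti fashion with the axial tertiary H8 to give 19-ethyl 15-methyl (13R)-3,3-(ethylenedioxy)labd-7-ene-15,19-dioate F4. TsOH in aqueous acetone removes the dioxolane to give 19-ethyl 15-methyl (13R)-3-oxolabd-7-ene-15,19-dioate F5. Because a peracid cannot be used beside the alkene, C2 is hydroxylated through the potassium enolate (KN(SiMe3)2, −78 °C) with 2-(phenylsulfonyl)-3-phenyloxaziridine to give 19-ethyl 15-methyl (13R)-2-hydroxy-3-oxolabd-7-ene-15,19-dioate F6. LiBH(s-Bu)3 then gives 19-ethyl 15-methyl (13R)-2,3-dihydroxylabd-7-ene-15,19-dioate F7, and acetonide formation under the conditions of step 23 returns to 30.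

Step 22. Hydride delivery along the axial direction would give the trans-diol, that is the wrong configuration at C3. The fallback sets both oxygens by cis-dihydroxylation of an alkene instead of by ketone reduction. From 24, NaBH4 should give the equatorial alcohol, 19-ethyl 15-methyl (13R)-3-hydroxy-7-[(trifluoromethylsulfonyl)oxy]labd-7-ene-15,19-dioate F8. NaH, CS2 and MeI convert it into the S-methyl xanthate, 19-ethyl 15-methyl (13R)-3-{[(methylsulfanyl)carbonothioyl]oxy}-7-[(trifluoromethylsulfonyl)oxy]labd-7-ene-15,19-dioate F9. Chugaev pyrolysis, which can only eliminate toward C2, gives 19-ethyl 15-methyl (13R)-7-[(trifluoromethylsulfonyl)oxy]labda-2,7-diene-15,19-dioate F10. OsO4 (catalytic) with NMO should then add both oxygens from the face opposite the axial C19 ester and the C20 methyl, the vinyl triflate being inert to the oxidant, and give 28.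

Further compounds
F1 | step 11 | ethyl (2S,3E,5Z)-5-[(tert-butyldimethylsilyl)oxy]-2-{2-[(3E)-5-hydroxy-3-methylpent-3-en-1-yl]-1,3-dioxolan-2-yl}-2-methylhepta-3,5-dienoate | OC/C=C(\C)CCC1(OCCO1)[C@@](C)(C(=O)OCC)/C=C/C(O[Si](C)(C)C(C)(C)C)=C/C
F2 | step 11 | ethyl (2S,3E,5Z)-5-[(tert-butyldimethylsilyl)oxy]-2-methyl-2-{2-[(3E)-3-methyl-5-oxopent-3-en-1-yl]-1,3-dioxolan-2-yl}hepta-3,5-dienoate | O=C/C=C(\C)CCC1(OCCO1)[C@@](C)(C(=O)OCC)/C=C/C(O[Si](C)(C)C(C)(C)C)=C/C
F3 | step 19 | 19-ethyl 15-methyl (13R)-3,3-(ethylenedioxy)-7-hydroxylabdane-15,19-dioate (7-OH axial, 8-methyl equatorial) | CCOC(=O)[C@@]1(C)[C@H]2C[C@H](O)[C@H](C)[C@@H](CC[C@@H](C)CC(=O)OC)[C@]2(C)CCC13OCCO3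
F4 | step 19 | 19-ethyl 15-methyl (13R)-3,3-(ethylenedioxy)labd-7-ene-15,19-dioate | CCOC(=O)[C@@]1(C)[C@H]2CC=C(C)[C@@H](CC[C@@H](C)CC(=O)OC)[C@]2(C)CCC13OCCO3
F5 | step 19 | 19-ethyl 15-methyl (13R)-3-oxolabd-7-ene-15,19-dioate | CCOC(=O)[C@@]1(C)[C@H]2CC=C(C)[C@@H](CC[C@@H](C)CC(=O)OC)[C@]2(C)CCC1=O
F6 | step 19 | 19-ethyl 15-methyl (13R)-2-hydroxy-3-oxolabd-7-ene-15,19-dioate (2-OH equatorial) | CCOC(=O)[C@@]1(C)[C@H]2CC=C(C)[C@@H](CC[C@@H](C)CC(=O)OC)[C@]2(C)C[C@H](O)C1=O
F7 | step 19 | 19-ethyl 15-methyl (13R)-2,3-dihydroxylabd-7-ene-15,19-dioate (2-OH equatorial, 3-OH axial) | CCOC(=O)[C@@]1(C)[C@H]2CC=C(C)[C@@H](CC[C@@H](C)CC(=O)OC)[C@]2(C)C[C@H](O)[C@@H]1O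
F8 | step 22 | 19-ethyl 15-methyl (13R)-3-hydroxy-7-[(trifluoromethylsulfonyl)oxy]labd-7-ene-15,19-dioate (3-OH equatorial) | CCOC(=O)[C@@]1(C)[C@H]2CC(OS(=O)(=O)C(F)(F)F)=C(C)[C@@H](CC[C@@H](C)CC(=O)OC)[C@]2(C)CC[C@H]1O
F9 | step 22 | 19-ethyl 15-methyl (13R)-3-{[(methylsulfanyl)carbonothioyl]oxy}-7-[(trifluoromethylsulfonyl)oxy]labd-7-ene-15,19-dioate | CCOC(=O)[C@@]1(C)[C@H]2CC(OS(=O)(=O)C(F)(F)F)=C(C)[C@@H](CC[C@@H](C)CC(=O)OC)[C@]2(C)CC[C@H]1OC(=S)SC
F10 | step 22 | 19-ethyl 15-methyl (13R)-7-[(trifluoromethylsulfonyl)oxy]labda-2,7-diene-15,19-dioate | CCOC(=O)[C@@]1(C)[C@H]2CC(OS(=O)(=O)C(F)(F)F)=C(C)[C@@H](CC[C@@H](C)CC(=O)OC)[C@]2(C)CC=C1
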